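**Retrosynthetic overview**

- Rings A, B and C and both stereocentres (C2, C3) are bought intact as (+)-aromadendrin, so no ring is formed in the route; only the two C-prenyl groups are added.
- The strategy rests on this feature: each prenylated carbon is within sigmatropic reach of a phenolic oxygen. C8 of ring A is para to O5, with the unsubstituted C6 as relay; C3' of ring B is ortho to O4'.
- The C8–C1'' and C3'–C1''' bonds are therefore cut back to O-allyl ethers: a 5-O-prenyl ether (Claisen then Cope shift) and a 4'-O-(1,1-dimethylallyl) ether (ortho-Claisen shift), both rearranged in one pot with catalytic Eu(fod)3.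
- The bis-ether comes from aromadendrin by 7-O-MOM protection, copper-catalysed 4'-O-propargylation, 3-O-acetylation, semihydrogenation and Mitsunobu 5-O-prenylation; deacetylation and MOM cleavage finish the synthesis.

Key step: step 6

Assumption: (+)-aromadendrin is bought as the single (2R,3R) enantiomer. The tertiary allyl ethers 6 and 8 are to be handled below 40 °C and purified on base-washed silica. MOM = methoxymethyl; prenyl = 3-methylbut-2-enyl; 1,1-dimethylallyl = 2-methylbut-3-en-2-yl; Eu(fod)3 = Eu(C10H10F7O2)3, europium tris(6,6,7,7,8,8,8-heptafluoro-2,2-dimethyloctane-3,5-dionate).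

**Step 1**
Reactants: 1 (+)-aromadendrin
Product: 2 (2R,3R)-7-O-MOM-aromadendrin
Conditions: MOMCl (1.05 equiv), iPr2NEt (1.2 equiv), DMF, −10 → 0 °C, Ar
Reagents that add atoms: chloromethyl methyl ether (MOMCl), COCCl
Why: Williamson-type O-alkylation with one equivalent of MOMCl should go to the 7-hydroxyl, the most acidic phenol (para to the C4 carbonyl), because the 5-hydroxyl is hydrogen-bonded to C4=O, the 4'-hydroxyl is a weaker acid and the 3-hydroxyl is an alcohol that the amine base does not deprotonate; no stereocentre is touched.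

**Step 2**
Reactants: 2 (2R,3R)-7-O-MOM-aromadendrin; 3 3-chloro-3-methylbut-1-yne
Product: 4 (2R,3R)-7-O-MOM-4'-O-(2-methylbut-3-yn-2-yl)aromadendrin
Conditions: CuCl2·2H2O (1 mol%), DBU (1.3 equiv), MeCN, −5 → 0 °C, Ar
Reagents that add atoms: none
Why: Copper-catalysed O-propargylation of a phenol with a tertiary propargylic chloride (substitution through a copper acetylide) should alkylate the 4'-phenoxide, the only unchelated phenol left, at the tertiary carbon; low temperature and short contact with DBU are chosen to keep ring C closed, and no stereocentre is formed.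

**Step 3**
Reactants: 4 (2R,3R)-7-O-MOM-4'-O-(2-methylbut-3-yn-2-yl)aromadendrin
Product: 5 (2R,3R)-3-O-acetyl-7-O-MOM-4'-O-(2-methylbut-3-yn-2-yl)aromadendrin
Conditions: Ac2O (1.5 equiv), pyridine, CH2Cl2, 0 °C → rt
Reagents that add atoms: acetic anhydride, CC(=O)OC(C)=O
Why: Pyridine-mediated O-acylation should take the secondary 3-hydroxyl, since the chelated 5-hydroxyl is the slowest hydroxyl of a flavonoid to acylate when DMAP is left out; the C3–O bond is not broken, so C3 keeps its configuration.

**Step 4**
Reactants: 5 (2R,3R)-3-O-acetyl-7-O-MOM-4'-O-(2-methylbut-3-yn-2-yl)aromadendrin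
Product: 6 (2R,3R)-3-O-acetyl-7-O-MOM-4'-O-(2-methylbut-3-en-2-yl)aromadendrin
Conditions: H2 (1 atm), Pd/CaCO3 poisoned with Pb(OAc)2 (Lindlar catalyst), quinoline, EtOAc, rt
Reagents that add atoms: none
Why: Lindlar semihydrogenation should stop at the vinyl stage on the poisoned catalyst, the terminal alkyne being the only reducible C–C multiple bond in 5 because the prenyl alkene is introduced only afterwards; no stereocentre is formed.

**Step 5**
Reactants: 6 (2R,3R)-3-O-acetyl-7-O-MOM-4'-O-(2-methylbut-3-en-2-yl)aromadendrin; 7 3-methylbut-2-en-1-ol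
Product: 8 (2R,3R)-3-O-acetyl-7-O-MOM-5-O-prenyl-4'-O-(2-methylbut-3-en-2-yl)aromadendrin
Conditions: PPh3, DIAD (1.5 equiv each), THF, 0 °C → rt
Reagents that add atoms: none
Why: Mitsunobu etherification: the 5-hydroxyl is now the only free hydroxyl, and SN2 attack of its phenoxide on the alkoxyphosphonium salt of the primary allylic alcohol should give the linear 5-O-prenyl ether under neutral conditions that spare the acetate, the MOM ether and the tertiary allyl ether; no stereocentre is involved.

**Step 6**
Reactants: 8 (2R,3R)-3-O-acetyl-7-O-MOM-5-O-prenyl-4'-O-(2-methylbut-3-en-2-yl)aromadendrin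
Product: 13 (2R,3R)-3-O-acetyl-7-O-MOM-lespedezaflavanone C, via ring A ortho-dienone 9 (not isolated), via ring A para-dienone 10 (not isolated), via 8-prenyl ring B ether 11 (not isolated), via ring B ortho-dienone 12 (not isolated)
Conditions: Eu(fod)3 [Eu(C10H10F7O2)3] (10 mol%), NaHCO3, PhCl, 85 °C, then 125 °C, Ar
Reagents that add atoms: none
Why: The trivalent europium centre of Eu(fod)3 binds O5 and the C4 carbonyl of 8 and thereby accelerates the aromatic Claisen shift of the 5-O-prenyl group to C6, giving dienone 9 with a reverse-prenyl group; a Cope shift across C6–C7=C8 then moves the group to C8 as a normal prenyl (dienone 10), and enolisation restores the chelated 5-hydroxyl in 11. At 125 °C the tertiary 1,1-dimethylallyl ether of ring B undergoes an uncatalysed ortho-Claisen shift through a chair transition state to C3' (dienone 12), whose enolisation gives the 4'-phenol 13 with the allyl unit inverted to a 3,3-dimethylallyl chain. The closest known reaction types are the europium-catalysed para-Claisen–Cope rearrangement of 5-O-prenylflavonoids and the thermal Claisen rearrangement of aryl 1,1-dimethylallyl ethers. No ring is closed and no stereocentre is formed; C2 and C3 are bystanders under these buffered, non-basic conditions. The selectivity needed is C8 over C6 on ring A: the quaternary reverse-prenyl group at C6 of 9 is compressed between the europium-bound C5 carbonyl and the 7-O-MOM group, so the Cope shift should outrun enolisation, which NaHCO3 further slows by removing traces of acid. On ring B the two ortho carbons C3' and C5' are equivalent and the para carbon is blocked, and the 7-O-MOM group keeps the new 8-prenyl group from cyclising onto O7.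

**Step 7**
Reactants: 13 (2R,3R)-3-O-acetyl-7-O-MOM-lespedezaflavanone C
Product: 14 (2R,3R)-7-O-MOM-lespedezaflavanone C
Conditions: K2CO3 (1 equiv), MeOH, 0 °C; AcOH quench
Reagents that add atoms: none
Why: Base-catalysed transesterification (Zemplén-type methanolysis) should cleave the acetate, which is activated by the adjacent C4 carbonyl, quickly at 0 °C while the prenyl groups and the MOM ether are inert; short contact at low temperature is chosen so that the phenoxides do not open ring C and C2 and C3 keep their configuration.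

**Step 8**
Reactants: 14 (2R,3R)-7-O-MOM-lespedezaflavanone C
Product: 15 lespedezaflavanone C
Conditions: HCl (ca. 1.5 M in MeOH), rt → 35 °C
Reagents that add atoms: none
Why: Acid-catalysed acetal exchange (MOM cleavage by methanolysis) should release the 7-hydroxyl with formation of dimethoxymethane; dilute acid near room temperature is chosen so that the 8- and 3'-prenyl groups do not cyclise onto the neighbouring phenols, and dihydroflavonols are configurationally stable to acid.

**Compound list**

1 | (+)-aromadendrin, (2R,3R)-3,5,7-trihydroxy-2-(4-hydroxyphenyl)chroman-4-one | Oc1ccc([C@H]2Oc3cc(O)cc(O)c3C(=O)[C@@H]2O)cc1 | starting material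
2 | (2R,3R)-7-O-MOM-aromadendrin | Oc1ccc([C@H]2Oc3cc(OCOC)cc(O)c3C(=O)[C@@H]2O)cc1 | intermediate
3 | 3-chloro-3-methylbut-1-yne | C#CC(C)(C)Cl | starting material
4 | (2R,3R)-7-O-MOM-4'-O-(2-methylbut-3-yn-2-yl)aromadendrin | C#CC(C)(C)Oc1ccc([C@H]2Oc3cc(OCOC)cc(O)c3C(=O)[C@@H]2O)cc1 | intermediate
5 | (2R,3R)-3-O-acetyl-7-O-MOM-4'-O-(2-methylbut-3-yn-2-yl)aromadendrin | C#CC(C)(C)Oc1ccc([C@H]2Oc3cc(OCOC)cc(O)c3C(=O)[C@@H]2OC(C)=O)cc1 | intermediate
6 | (2R,3R)-3-O-acetyl-7-O-MOM-4'-O-(2-methylbut-3-en-2-yl)aromadendrin | C=CC(C)(C)Oc1ccc([C@H]2Oc3cc(OCOC)cc(O)c3C(=O)[C@@H]2OC(C)=O)cc1 | intermediate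
7 | 3-methylbut-2-en-1-ol (prenol) | CC(C)=CCO | starting material
8 | (2R,3R)-3-O-acetyl-7-O-MOM-5-O-prenyl-4'-O-(2-methylbut-3-en-2-yl)aromadendrin (key-step precursor) | C=CC(C)(C)Oc1ccc([C@H]2Oc3cc(OCOC)cc(OCC=C(C)C)c3C(=O)[C@@H]2OC(C)=O)cc1 | intermediate
9 | ring A ortho-dienone: 5-oxo-5,6-dihydro tautomer carrying 6-(2-methylbut-3-en-2-yl), ring B ether intact, C6 configuration undefined | C=CC(C)(C)Oc1ccc([C@H]2OC3=C(C(=O)C(C(C)(C)C=C)C(OCOC)=C3)C(=O)[C@@H]2OC(C)=O)cc1 | intermediate
10 | ring A para-dienone: 5-oxo-5,8-dihydro tautomer carrying 8-prenyl, ring B ether intact, C8 configuration undefined | C=CC(C)(C)Oc1ccc([C@H]2OC3=C(C(=O)C=C(OCOC)C3CC=C(C)C)C(=O)[C@@H]2OC(C)=O)cc1 | intermediate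
11 | (2R,3R)-3-O-acetyl-7-O-MOM-8-prenyl-4'-O-(2-methylbut-3-en-2-yl)aromadendrin | C=CC(C)(C)Oc1ccc([C@H]2Oc3c(CC=C(C)C)c(OCOC)cc(O)c3C(=O)[C@@H]2OC(C)=O)cc1 | intermediate
12 | ring B ortho-dienone: 4'-oxo-3'-prenyl-3',4'-dihydro tautomer of 13, C3' configuration undefined | O=C1C(CC=C(C)C)C=C([C@H]2Oc3c(CC=C(C)C)c(OCOC)cc(O)c3C(=O)[C@@H]2OC(C)=O)C=C1 | intermediate
13 | (2R,3R)-3-O-acetyl-7-O-MOM-lespedezaflavanone C (key-step product) | CC(C)=CCc1cc([C@H]2Oc3c(CC=C(C)C)c(OCOC)cc(O)c3C(=O)[C@@H]2OC(C)=O)ccc1O | intermediate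
14 | (2R,3R)-7-O-MOM-lespedezaflavanone C | CC(C)=CCc1cc([C@H]2Oc3c(CC=C(C)C)c(OCOC)cc(O)c3C(=O)[C@@H]2O)ccc1O | intermediate
15 | lespedezaflavanone C, (2R,3R)-3,5,7-trihydroxy-2-(4-hydroxy-3-prenylphenyl)-8-prenylchroman-4-one | CC(C)=CCc1cc([C@H]2Oc3c(CC=C(C)C)c(O)cc(O)c3C(=O)[C@@H]2O)ccc1O | target

**Step count**

Total steps: 8. Longest linear sequence: 8 steps, from 1 to 15.

**Steps most likely to fail**

Step 6. The tertiary ring B ether may ionise on the Lewis acid and lose its C5 unit before it can rearrange, while ring A still needs the long europium-catalysed phase. The fallback separates the two shifts. It sets out from 8: heating without any Lewis acid in N,N-diethylaniline at 120 °C, where the primary 5-O-prenyl ether is thermally stable, should rearrange ring B only and give (2R,3R)-3-O-acetyl-7-O-MOM-5-O-prenyl-3'-prenylaromadendrin F1. F1 is then submitted alone to the europium-catalysed Claisen–Cope shift (Eu(fod)3, NaHCO3, PhCl, 85 °C) and the route is rejoined at 13.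

Step 2. The 4'-phenoxide formed with DBU may open ring C through a quinone methide and erode the C2 configuration, and O5 may be alkylated as well. The fallback installs the tertiary allyl ether directly and without amine base by palladium-catalysed O-allylation. It sets out from 2: Pd(PPh3)4 (zerovalent palladium) and tert-butyl 2-methylbut-3-en-2-yl carbonate F2 (made from 2-methylbut-3-en-2-ol, n-BuLi and Boc2O) in THF at 0 °C should give (2R,3R)-7-O-MOM-4'-O-(2-methylbut-3-en-2-yl)aromadendrin F3. The phenoxide attacks the more substituted end of the π-allyl palladium intermediate under kinetic control, and the reaction is stopped before the ether equilibrates to the linear isomer. Acetylation of F3 (Ac2O, pyridine, 0 °C) rejoins the route at 6, and the semihydrogenation is no longer needed.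

Step 1. The two unchelated phenols may not be told apart well enough, so that the 4'-hydroxyl is alkylated too. The fallback differentiates O7 by selective deacylation instead of selective alkylation. It sets out from 1: Ac2O, pyridine and DMAP give (2R,3R)-3,5,7,4'-tetra-O-acetylaromadendrin F4. Thiophenol and imidazole in N-methylpyrrolidone should remove only the 7-O-acetyl group, the most electrophilic aryl ester because its phenoxide is para to the C4 carbonyl, giving (2R,3R)-3,5,4'-tri-O-acetylaromadendrin F5. MOMCl and iPr2NEt then give (2R,3R)-3,5,4'-tri-O-acetyl-7-O-MOM-aromadendrin F6, and methanolysis of the three acetates (K2CO3, MeOH, 0 °C) rejoins the route at 2.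

**Further compounds**

F1 | step 6 | (2R,3R)-3-O-acetyl-7-O-MOM-5-O-prenyl-3'-prenylaromadendrin | CC(C)=CCc1cc([C@H]2Oc3cc(OCOC)cc(OCC=C(C)C)c3C(=O)[C@@H]2OC(C)=O)ccc1O
F2 | step 2 | tert-butyl 2-methylbut-3-en-2-yl carbonate | C=CC(C)(C)OC(=O)OC(C)(C)C
F3 | step 2 | (2R,3R)-7-O-MOM-4'-O-(2-methylbut-3-en-2-yl)aromadendrin | C=CC(C)(C)Oc1ccc([C@H]2Oc3cc(OCOC)cc(O)c3C(=O)[C@@H]2O)cc1
F4 | step 1 | (2R,3R)-3,5,7,4'-tetra-O-acetylaromadendrin | CC(=O)Oc1ccc([C@H]2Oc3cc(OC(C)=O)cc(OC(C)=O)c3C(=O)[C@@H]2OC(C)=O)cc1
F5 | step 1 | (2R,3R)-3,5,4'-tri-O-acetylaromadendrin | CC(=O)Oc1ccc([C@H]2Oc3cc(O)cc(OC(C)=O)c3C(=O)[C@@H]2OC(C)=O)cc1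
F6 | step 1 | (2R,3R)-3,5,4'-tri-O-acetyl-7-O-MOM-aromadendrin | CC(=O)Oc1ccc([C@H]2Oc3cc(OCOC)cc(OC(C)=O)c3C(=O)[C@@H]2OC(C)=O)cc1
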